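**Retrosynthetic overview**

1. Atom labels: lactone ring A = O, C1(=O), C2, C3, C4; 1,2-dioxane ring B = C3, C4, C5, C6, O, O; side chain C7–C14 on C6. Ring B is closed last, by oxa-Michael addition of a C6 hydroperoxide to C3 of a butenolide (O–C3 bond), where the cis ring fusion fixes C3.
2. Ring A is closed before that, by the C3–C4 bond: a rhodium carbenoid at C3 of a diazopyruvate ester inserts into the C4–H bond of a secondary carbinol ester with retention. The C2 keto group left behind is then turned into the C2=C3 double bond.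
3. Enabling feature: C4 is a fully substituted carbinol carbon carrying the ring-A oxygen, a methyl group and C5, and C3 lies 1,5 to C4 through O–C1–C2. The quaternary ring-fusion carbon can therefore be made from a stereodefined C4–H methine.
4. The C6–OOH and C4–OH groups come from one 2,2,4-trisubstituted oxetane (C4–O–C6) by Lewis-acid perhydrolysis with inversion at C6. The oxetane comes from a 1,3-diol made by allylic-strain-controlled epoxidation and hydride opening of an (E)-allylic alcohol built from (R)-but-3-yn-2-ol and an Evans-derived C7–C11 iodide (C8).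
5. The C10–C13 diene is completed late, by Suzuki coupling at C11–C12 of a vinyl iodide made by carboalumination, so that it never meets the acid or the carbenoid.

Key step: step 15

Remark: "Cn" in the text means the atom labels above, in which the target is (3S,4S,6R,8R,10E,12E); CIP descriptors in the names of intermediates change wherever substituent priorities change, although no centre is touched.

Step 1
Reactants: 1 (S)-4-benzyl-3-propionyloxazolidin-2-one; 2 3-bromo-1-(trimethylsilyl)prop-1-yne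
Product: 4 (S)-4-benzyl-3-[(R)-2-methyl-5-(trimethylsilyl)pent-4-ynoyl]oxazolidin-2-one, via sodium enolate 3 (not isolated)
Conditions: NaHMDS, THF, −78 °C; then 2, −78 → −40 °C
Reagents that add atoms: none
Why: Evans alkylation, in which the chelated (Z)-enolate should be alkylated by the propargylic bromide on the face opposite the benzyl group, setting C8.

Step 2
Reactants: 4 (S)-4-benzyl-3-[(R)-2-methyl-5-(trimethylsilyl)pent-4-ynoyl]oxazolidin-2-one
Product: 5 (R)-2-methyl-5-(trimethylsilyl)pent-4-yn-1-ol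
Conditions: LiBH4, MeOH (1 equiv), Et2O, 0 °C
Reagents that add atoms: none
Why: Reductive cleavage of the imide should give the primary alcohol (C7) without touching C8 or the silylalkyne, and the auxiliary is recovered.

Step 3
Reactants: 5 (R)-2-methyl-5-(trimethylsilyl)pent-4-yn-1-ol
Product: 6 (R)-(5-iodo-4-methylpent-1-yn-1-yl)trimethylsilane
Conditions: I2, PPh3, imidazole, CH2Cl2, 0 °C
Reagents that add atoms: iodine II
Why: Appel-type iodination of a primary alcohol by SN2 at CH2, which leaves the adjacent stereocentre untouched.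

Step 4
Reactants: 7 (R)-but-3-yn-2-ol; 6 (R)-(5-iodo-4-methylpent-1-yn-1-yl)trimethylsilane
Product: 9 (2R,6S)-6-methyl-9-(trimethylsilyl)nona-3,8-diyn-2-ol, via dilithium alkynolate 8 (not isolated)
Conditions: n-BuLi (2 equiv), THF/DMPU, −78 → 0 °C; then 6, 0 °C → rt
Reagents that add atoms: none
Why: Alkylation of the alkoxide–acetylide dianion at carbon by the primary iodide (SN2) should form the C6–C7 bond and bring in C4 as the (R)-carbinol from the chiral pool.

Step 5
Reactants: 9 (2R,6S)-6-methyl-9-(trimethylsilyl)nona-3,8-diyn-2-ol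
Product: 11 (2R,3Z,6R)-4-iodo-6-methyl-9-(trimethylsilyl)non-3-en-8-yn-2-ol, via sodium alkenylaluminate 10 (not isolated)
Conditions: NaAlH2(OCH2CH2OMe)2, THF, 0 °C → rt; then EtOAc; then I2, −78 °C
Reagents that add atoms: iodine II
Why: Alkoxide-directed trans-hydroalumination of the propargylic alcohol puts hydride on C5 and aluminium on C6, and iodinolysis with retention should give the (Z)-iodoalkene, while the undirected silylalkyne stays intact.

Step 6
Reactants: 11 (2R,3Z,6R)-4-iodo-6-methyl-9-(trimethylsilyl)non-3-en-8-yn-2-ol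
Product: 12 (2R,3E,6S)-4,6-dimethyl-9-(trimethylsilyl)non-3-en-8-yn-2-ol
Conditions: Me2CuLi (from MeLi and CuI, excess), Et2O, 0 °C
Reagents that add atoms: lithium dimethylcuprate [Li+].C[Cu-]C
Why: Cuprate cross-coupling at the vinyl iodide with retention of geometry should give the (E)-trisubstituted allylic alcohol with the new methyl on C6 cis to C4.

Step 7
Reactants: 12 (2R,3E,6S)-4,6-dimethyl-9-(trimethylsilyl)non-3-en-8-yn-2-ol
Product: 13 (1R)-1-[(2S,3S)-3-methyl-3-[(2R)-2-methyl-5-(trimethylsilyl)pent-4-yn-1-yl]oxiran-2-yl]ethan-1-ol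
Conditions: mCPBA, NaHCO3, CH2Cl2, 0 °C
Reagents that add atoms: mCPBA OOC(=O)c1cccc(Cl)c1
Why: Hydroxyl-directed peracid epoxidation, in which allylic 1,3-strain with the cis methyl on C6 holds the C4–H in the alkene plane so that oxygen is delivered syn to the hydroxyl (threo epoxy alcohol), setting C6 from C4.

Step 8
Reactants: 13 (1R)-1-[(2S,3S)-3-methyl-3-[(2R)-2-methyl-5-(trimethylsilyl)pent-4-yn-1-yl]oxiran-2-yl]ethan-1-ol
Product: 14 (2R,4S,6R)-4,6-dimethyl-9-(trimethylsilyl)non-8-yne-2,4-diol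
Conditions: NaAlH2(OCH2CH2OMe)2, THF, 0 °C
Reagents that add atoms: none
Why: Intramolecular hydride delivery from the alkoxyaluminate to C5 of the 2,3-epoxy alcohol should give the 1,3-diol, and the tertiary C6–O bond is not broken.

Step 9
Reactants: 14 (2R,4S,6R)-4,6-dimethyl-9-(trimethylsilyl)non-8-yne-2,4-diol
Product: 15 (2R,4S,6R)-4,6-dimethylnon-8-yne-2,4-diol
Conditions: K2CO3 (cat.), MeOH, rt
Reagents that add atoms: none
Why: Base-catalysed methanolysis of the alkynyl C–Si bond frees the terminal alkyne.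

Step 10
Reactants: 15 (2R,4S,6R)-4,6-dimethylnon-8-yne-2,4-diol
Product: 17 (2R,4S,6R,8E)-9-iodo-4,6,8-trimethylnon-8-ene-2,4-diol, via alkenylalane 16 (not isolated)
Conditions: Me3Al (excess), Cp2ZrCl2, CH2Cl2, 0 °C → rt; then I2, THF, −30 °C
Reagents that add atoms: trimethylaluminium C[Al](C)C; iodine II
Why: Negishi zirconium-catalysed syn carboalumination of the terminal alkyne (hydroxyls masked as aluminium alkoxides) followed by iodinolysis with retention should give the (E)-2-methyl-1-iodoalkene C10=C11.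

Step 11
Reactants: 17 (2R,4S,6R,8E)-9-iodo-4,6,8-trimethylnon-8-ene-2,4-diol
Product: 19 (2S,4S)-2-[(2R,4E)-5-iodo-2,4-dimethylpent-4-en-1-yl]-2,4-dimethyloxetane, via mesylate 18 (not isolated)
Conditions: MsCl, Et3N, CH2Cl2, −20 °C; then NaH, THF, 0 → 40 °C
Reagents that add atoms: none
Why: Selective mesylation of the secondary hydroxyl and intramolecular Williamson displacement (4-exo-tet) by the tertiary alkoxide should close the oxetane with inversion at C4.

Step 12
Reactants: 19 (2S,4S)-2-[(2R,4E)-5-iodo-2,4-dimethylpent-4-en-1-yl]-2,4-dimethyloxetane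
Product: 20 (2S,4R,6R,8E)-4-hydroperoxy-9-iodo-4,6,8-trimethylnon-8-en-2-ol
Conditions: H2O2 (anhydrous, in Et2O), Me3SiOTf (cat.), Et2O, −78 → −20 °C
Reagents that add atoms: hydrogen peroxide OO
Why: Lewis-acid-mediated opening of the oxetane by hydrogen peroxide at the tertiary carbon (tight ion pair, SN2-like) should proceed with inversion at C6 and leave the C4–O bond intact.

Step 13
Reactants: 20 (2S,4R,6R,8E)-4-hydroperoxy-9-iodo-4,6,8-trimethylnon-8-en-2-ol
Product: 21 (2S,4R,6R,8E)-4-[(tert-butyldimethylsilyl)peroxy]-9-iodo-4,6,8-trimethylnon-8-en-2-ol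
Conditions: TBSCl (1.05 equiv), imidazole, DMF, −20 °C
Reagents that add atoms: tert-butyldimethylsilyl chloride CC(C)(C)[Si](C)(C)Cl
Why: The more acidic and more nucleophilic hydroperoxide should be silylated ahead of the hindered secondary alcohol.

Step 14
Reactants: 21 (2S,4R,6R,8E)-4-[(tert-butyldimethylsilyl)peroxy]-9-iodo-4,6,8-trimethylnon-8-en-2-ol
Product: 23 (2S,4R,6R,8E)-4-[(tert-butyldimethylsilyl)peroxy]-9-iodo-4,6,8-trimethylnon-8-en-2-yl 3-diazo-2-oxopropanoate, via chlorooxoacetate 22 (not isolated)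
Conditions: (COCl)2, pyridine, CH2Cl2, −20 → 0 °C; evaporate; then CH2N2 (excess), Et2O, 0 °C
Reagents that add atoms: oxalyl chloride O=C(Cl)C(=O)Cl; diazomethane C=[N+]=[N-]
Why: O-acylation of the secondary alcohol by oxalyl chloride and acylation of diazomethane by the resulting acid chloride (as in the first stage of an Arndt–Eistert sequence) should give the diazopyruvate ester with C1, C2 and C3 in place.

Step 15
Reactants: 23 (2S,4R,6R,8E)-4-[(tert-butyldimethylsilyl)peroxy]-9-iodo-4,6,8-trimethylnon-8-en-2-yl 3-diazo-2-oxopropanoate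
Product: 24 (5S)-5-[(2R,4R,6E)-2-[(tert-butyldimethylsilyl)peroxy]-7-iodo-2,4,6-trimethylhept-6-en-1-yl]-5-methyldihydrofuran-2,3-dione
Conditions: Rh2(OAc)4 (cat.), CH2Cl2, rt, slow addition at high dilution
Reagents that add atoms: none
Why: Proposed new method: Rh2(OAc)4 should decompose the diazo ketone with loss of N2 to an electrophilic rhodium carbenoid at C3, which inserts in a concerted three-centre fashion into the tertiary C4–H bond. The closest known reaction types are the rhodium-carbenoid C–H insertion next to an ether oxygen that turns alkoxymethyl diazomethyl ketones into 3(2H)-furanones, and the β-lactone-forming insertion of diazomalonate esters into their alkoxy methine C–H; a diazopyruvate ester closing a five-membered α-keto lactone has not been shown. The step closes ring A (O, C1, C2, C3, C4) through the C3–C4 bond by a 1,5-insertion with a five-membered transition state. The new quaternary centre C4 is controlled by the (S)-carbinol centre of 23, because concerted insertion goes with retention at the C–H carbon. The step needs site selectivity for the C4 methine over the 1,6-related CH2 and CH3 hydrogens, the peroxide oxygens and the iodoalkene; the ring-size preference, the tertiary oxygen-bearing C–H, the eight-membered ring that ylide formation at the peroxide would require and the hindered, electron-poor iodoalkene should secure it, and high dilution should suppress carbene dimerisation.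

Step 16
Reactants: 24 (5S)-5-[(2R,4R,6E)-2-[(tert-butyldimethylsilyl)peroxy]-7-iodo-2,4,6-trimethylhept-6-en-1-yl]-5-methyldihydrofuran-2,3-dione
Product: 25 (3RS,5R)-5-[(2R,4R,6E)-2-[(tert-butyldimethylsilyl)peroxy]-7-iodo-2,4,6-trimethylhept-6-en-1-yl]-3-hydroxy-5-methyldihydrofuran-2(3H)-one
Conditions: NaBH4, CeCl3·7H2O, MeOH, −40 °C
Reagents that add atoms: none
Why: Luche reduction of the keto tautomer at C2 should give the α-hydroxy lactone without touching the lactone, the silyl peroxide or the iodoalkene; the C2 configuration is irrelevant because it is removed in step 17.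

Step 17
Reactants: 25 (3RS,5R)-5-[(2R,4R,6E)-2-[(tert-butyldimethylsilyl)peroxy]-7-iodo-2,4,6-trimethylhept-6-en-1-yl]-3-hydroxy-5-methyldihydrofuran-2(3H)-one
Product: 27 (5S)-5-[(2R,4R,6E)-2-[(tert-butyldimethylsilyl)peroxy]-7-iodo-2,4,6-trimethylhept-6-en-1-yl]-5-methylfuran-2(5H)-one, via mesylate 26 (not isolated)
Conditions: MsCl, Et3N, CH2Cl2, 0 °C; then DBU, rt
Reagents that add atoms: none
Why: Mesylation of the C2 hydroxyl and base-induced elimination with a C3 hydrogen into conjugation with the lactone should give the butenolide, in which C3 is the Michael acceptor carbon.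

Step 18
Reactants: 28 but-2-yn-1-ylbenzene
Product: 29 (Z)-4,4,5,5-tetramethyl-2-(4-phenylbut-2-en-2-yl)-1,3,2-dioxaborolane (boron trans to the benzyl group)
Conditions: pinacolborane, Cp2Zr(H)Cl (cat.), Et3N (cat.), neat, 60 °C
Reagents that add atoms: pinacolborane CC1(C)OBOC1(C)C
Why: Zirconium-hydride-catalysed syn hydroboration of the internal alkyne should place boron on the less hindered, methyl-bearing carbon (C12) cis to hydrogen; any regioisomer is removed by chromatography.

Step 19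
Reactants: 27 (5S)-5-[(2R,4R,6E)-2-[(tert-butyldimethylsilyl)peroxy]-7-iodo-2,4,6-trimethylhept-6-en-1-yl]-5-methylfuran-2(5H)-one; 29 (Z)-4,4,5,5-tetramethyl-2-(4-phenylbut-2-en-2-yl)-1,3,2-dioxaborolane
Product: 30 (5S)-5-[(2R,4R,6E,8E)-2-[(tert-butyldimethylsilyl)peroxy]-2,4,6,8-tetramethyl-10-phenyldeca-6,8-dien-1-yl]-5-methylfuran-2(5H)-one
Conditions: Pd(dppf)Cl2 (cat.), K3PO4, THF/H2O (degassed), rt
Reagents that add atoms: none
Why: Suzuki–Miyaura coupling forms C11–C12 with retention at both alkenes, and silyl-protected tertiary peroxides are of a type known to survive zerovalent-palladium cross-coupling under mild base.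

Step 20
Reactants: 30 (5S)-5-[(2R,4R,6E,8E)-2-[(tert-butyldimethylsilyl)peroxy]-2,4,6,8-tetramethyl-10-phenyldeca-6,8-dien-1-yl]-5-methylfuran-2(5H)-one
Product: 32 (3R,4aS,7aS)-3,4a-dimethyl-3-[(2R,4E,6E)-2,4,6-trimethyl-8-phenylocta-4,6-dien-1-yl]tetrahydrofuro[3,2-c][1,2]dioxin-6-one (CNP0272658.1), via hydroperoxide 31 (not isolated)
Conditions: Bu4NF, AcOH, THF, 0 °C; then Et2NH (cat.), CF3CH2OH, rt
Reagents that add atoms: none
Why: Fluoride removes the silyl group, and amine-catalysed intramolecular oxa-Michael addition (6-exo-trig) of the C6 hydroperoxide to C3 can only occur from the face of the C5 tether, which should give the cis-fused rings A and B and set C3.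

**Compound list**

1 | (S)-4-benzyl-3-propionyloxazolidin-2-one | CCC(=O)N1[C@@H](Cc2ccccc2)COC1=O | starting material
2 | 3-bromo-1-(trimethylsilyl)prop-1-yne | C[Si](C)(C)C#CCBr | starting material
3 | sodium (Z)-enolate of 1 | C/C=C(\[O-])N1[C@@H](Cc2ccccc2)COC1=O.[Na+] | intermediate
4 | (S)-4-benzyl-3-[(R)-2-methyl-5-(trimethylsilyl)pent-4-ynoyl]oxazolidin-2-one | C[Si](C)(C)C#CC[C@@H](C)C(=O)N1[C@@H](Cc2ccccc2)COC1=O | intermediate
5 | (R)-2-methyl-5-(trimethylsilyl)pent-4-yn-1-ol | C[Si](C)(C)C#CC[C@@H](C)CO | intermediate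
6 | (R)-(5-iodo-4-methylpent-1-yn-1-yl)trimethylsilane | C[Si](C)(C)C#CC[C@@H](C)CI | intermediate
7 | (R)-but-3-yn-2-ol | C[C@@H](O)C#C | starting material
8 | dilithium alkynolate of 7 (O,C-dianion) | C[C@@H]([O-])C#[C-].[Li+].[Li+] | intermediate
9 | (2R,6S)-6-methyl-9-(trimethylsilyl)nona-3,8-diyn-2-ol | C[Si](C)(C)C#CC[C@@H](C)CC#C[C@@H](C)O | intermediate
10 | sodium alkenylaluminate from 9 (five-membered O–Al–C=C ring, two 2-methoxyethoxy groups on aluminium) | C[C@H]1O[Al-](OCCOC)(OCCOC)C(C[C@H](C)CC#C[Si](C)(C)C)=C1.[Na+] | intermediate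
11 | (2R,3Z,6R)-4-iodo-6-methyl-9-(trimethylsilyl)non-3-en-8-yn-2-ol | C[Si](C)(C)C#CC[C@@H](C)C/C(I)=C/[C@@H](C)O | intermediate
12 | (2R,3E,6S)-4,6-dimethyl-9-(trimethylsilyl)non-3-en-8-yn-2-ol | C[Si](C)(C)C#CC[C@@H](C)C/C(C)=C/[C@@H](C)O | intermediate
13 | (1R)-1-[(2S,3S)-3-methyl-3-[(2R)-2-methyl-5-(trimethylsilyl)pent-4-yn-1-yl]oxiran-2-yl]ethan-1-ol | C[Si](C)(C)C#CC[C@@H](C)C[C@]1(C)O[C@H]1[C@@H](C)O | intermediate
14 | (2R,4S,6R)-4,6-dimethyl-9-(trimethylsilyl)non-8-yne-2,4-diol | C[Si](C)(C)C#CC[C@@H](C)C[C@@](O)(C)C[C@@H](C)O | intermediate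
15 | (2R,4S,6R)-4,6-dimethylnon-8-yne-2,4-diol | C#CC[C@@H](C)C[C@@](O)(C)C[C@@H](C)O | intermediate
16 | (E)-alkenyl(dimethyl)alane from 15, both hydroxyls as dimethylaluminium alkoxides | C[Al](C)/C=C(\C)C[C@@H](C)C[C@@](O[Al](C)C)(C)C[C@@H](C)O[Al](C)C | intermediate
17 | (2R,4S,6R,8E)-9-iodo-4,6,8-trimethylnon-8-ene-2,4-diol | I/C=C(\C)C[C@@H](C)C[C@@](O)(C)C[C@@H](C)O | intermediate
18 | (2R,4S,6R,8E)-4-hydroxy-9-iodo-4,6,8-trimethylnon-8-en-2-yl methanesulfonate | I/C=C(\C)C[C@@H](C)C[C@@](O)(C)C[C@@H](C)OS(C)(=O)=O | intermediate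
19 | (2S,4S)-2-[(2R,4E)-5-iodo-2,4-dimethylpent-4-en-1-yl]-2,4-dimethyloxetane | I/C=C(\C)C[C@@H](C)C[C@@]1(C)C[C@H](C)O1 | intermediate
20 | (2S,4R,6R,8E)-4-hydroperoxy-9-iodo-4,6,8-trimethylnon-8-en-2-ol | I/C=C(\C)C[C@@H](C)C[C@](OO)(C)C[C@H](C)O | intermediate
21 | (2S,4R,6R,8E)-4-[(tert-butyldimethylsilyl)peroxy]-9-iodo-4,6,8-trimethylnon-8-en-2-ol | I/C=C(\C)C[C@@H](C)C[C@](OO[Si](C)(C)C(C)(C)C)(C)C[C@H](C)O | intermediate
22 | (2S,4R,6R,8E)-4-[(tert-butyldimethylsilyl)peroxy]-9-iodo-4,6,8-trimethylnon-8-en-2-yl 2-chloro-2-oxoacetate | I/C=C(\C)C[C@@H](C)C[C@](OO[Si](C)(C)C(C)(C)C)(C)C[C@H](C)OC(=O)C(=O)Cl | intermediate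
23 | (2S,4R,6R,8E)-4-[(tert-butyldimethylsilyl)peroxy]-9-iodo-4,6,8-trimethylnon-8-en-2-yl 3-diazo-2-oxopropanoate | I/C=C(\C)C[C@@H](C)C[C@](OO[Si](C)(C)C(C)(C)C)(C)C[C@H](C)OC(=O)C(=O)C=[N+]=[N-] | intermediate
24 | (5S)-5-[(2R,4R,6E)-2-[(tert-butyldimethylsilyl)peroxy]-7-iodo-2,4,6-trimethylhept-6-en-1-yl]-5-methyldihydrofuran-2,3-dione (in equilibrium with its 3-hydroxyfuran-2(5H)-one enol) | I/C=C(\C)C[C@@H](C)C[C@](OO[Si](C)(C)C(C)(C)C)(C)C[C@]1(C)OC(=O)C(=O)C1 | intermediate
25 | (3RS,5R)-5-[(2R,4R,6E)-2-[(tert-butyldimethylsilyl)peroxy]-7-iodo-2,4,6-trimethylhept-6-en-1-yl]-3-hydroxy-5-methyldihydrofuran-2(3H)-one | I/C=C(\C)C[C@@H](C)C[C@](OO[Si](C)(C)C(C)(C)C)(C)C[C@]1(C)OC(=O)C(O)C1 | intermediate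
26 | 3-methanesulfonate of 25 | I/C=C(\C)C[C@@H](C)C[C@](OO[Si](C)(C)C(C)(C)C)(C)C[C@]1(C)OC(=O)C(OS(C)(=O)=O)C1 | intermediate
27 | (5S)-5-[(2R,4R,6E)-2-[(tert-butyldimethylsilyl)peroxy]-7-iodo-2,4,6-trimethylhept-6-en-1-yl]-5-methylfuran-2(5H)-one | I/C=C(\C)C[C@@H](C)C[C@](OO[Si](C)(C)C(C)(C)C)(C)C[C@]1(C)OC(=O)C=C1 | intermediate
28 | but-2-yn-1-ylbenzene | CC#CCc1ccccc1 | starting material
29 | (Z)-4,4,5,5-tetramethyl-2-(4-phenylbut-2-en-2-yl)-1,3,2-dioxaborolane | CC(=C\Cc1ccccc1)/B1OC(C)(C)C(C)(C)O1 | intermediate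
30 | (5S)-5-[(2R,4R,6E,8E)-2-[(tert-butyldimethylsilyl)peroxy]-2,4,6,8-tetramethyl-10-phenyldeca-6,8-dien-1-yl]-5-methylfuran-2(5H)-one | CC(=C\Cc1ccccc1)/C=C(\C)C[C@@H](C)C[C@](OO[Si](C)(C)C(C)(C)C)(C)C[C@]1(C)OC(=O)C=C1 | intermediate
31 | (5S)-5-[(2R,4R,6E,8E)-2-hydroperoxy-2,4,6,8-tetramethyl-10-phenyldeca-6,8-dien-1-yl]-5-methylfuran-2(5H)-one | CC(=C\Cc1ccccc1)/C=C(\C)C[C@@H](C)C[C@](OO)(C)C[C@]1(C)OC(=O)C=C1 | intermediate
32 | (3R,4aS,7aS)-3,4a-dimethyl-3-[(2R,4E,6E)-2,4,6-trimethyl-8-phenylocta-4,6-dien-1-yl]tetrahydrofuro[3,2-c][1,2]dioxin-6-one (CNP0272658.1) | CC(=C\Cc1ccccc1)/C=C(\C)C[C@@H](C)C[C@]1(C)C[C@]2(C)OC(=O)C[C@@H]2OO1 | target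

**Step count and risks**

Total step count: 20. Longest linear sequence: 19 steps (steps 1–17, 19 and 20; step 18 prepares the coupling partner).

Steps most likely to fail:

Step 15 (proposed new method). The insertion into a C–H bond that is deactivated by the acyloxy group, and that needs the less favoured ester conformer, may lose out to carbene dimerisation, 1,6-insertion or reaction at the iodoalkene. The fallback uses known chemistry, sets out from 21 and returns at 27. Dess–Martin oxidation of 21 should give the methyl ketone (4R,6R,8E)-4-[(tert-butyldimethylsilyl)peroxy]-9-iodo-4,6,8-trimethylnon-8-en-2-one F1. Addition of vinylmagnesium bromide with CeCl3 at −78 °C makes the C3–C4 bond without stereocontrol and should give the tertiary allylic alcohol (3S,5R,7R,9E)-5-[(tert-butyldimethylsilyl)peroxy]-10-iodo-3,5,7,9-tetramethyldeca-1,9-dien-3-ol F2 together with its (3R,5R,7R,9E) epimer F3, which is removed by chromatography. Acylation of F2 with acryloyl chloride, i-Pr2NEt and DMAP should give (3S,5R,7R,9E)-5-[(tert-butyldimethylsilyl)peroxy]-10-iodo-3,5,7,9-tetramethyldeca-1,9-dien-3-yl acrylate F4. Ring-closing metathesis of F4 with the second-generation Grubbs catalyst, a reaction type that tolerates peroxides, should close ring A and give 27.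

Step 12. Ionisation of the activated oxetane to a free tertiary cation would erode the inversion at C6 and open elimination pathways, and some opening at C4 is possible. The fallback gives up stereocontrol at C6, sets out from 17 and returns at 20. Mitsunobu esterification of the secondary hydroxyl of 17 (4-nitrobenzoic acid, PPh3, diisopropyl azodicarboxylate) inverts C4 and should give (2S,4S,6R,8E)-4-hydroxy-9-iodo-4,6,8-trimethylnon-8-en-2-yl 4-nitrobenzoate F5. Acid-catalysed perhydrolysis of the tertiary alcohol (50% H2O2, cat. H2SO4) by an SN1 path should give (2S,4R,6R,8E)-4-hydroperoxy-9-iodo-4,6,8-trimethylnon-8-en-2-yl 4-nitrobenzoate F6 and its (2S,4S,6R,8E) epimer F7, which are separated by chromatography. Methanolysis of F6 (K2CO3, MeOH) should give 20.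

Step 17. Elimination at the α-mesyloxy lactone may be overtaken by substitution, or DBU may strip the silyl peroxide and trigger ring closure before the side chain is complete. The fallback removes the C2 oxygen by another route, sets out from 24 and returns at 30. Triflation of the enol of 24 (Tf2O, 2,6-lutidine, −78 °C) should give (5S)-5-[(2R,4R,6E)-2-[(tert-butyldimethylsilyl)peroxy]-7-iodo-2,4,6-trimethylhept-6-en-1-yl]-5-methyl-2-oxo-2,5-dihydrofuran-3-yl trifluoromethanesulfonate F8. Iodide-selective Suzuki–Miyaura coupling of F8 with 29 (Pd(PPh3)4, K3PO4, rt) should give (5S)-5-[(2R,4R,6E,8E)-2-[(tert-butyldimethylsilyl)peroxy]-2,4,6,8-tetramethyl-10-phenyldeca-6,8-dien-1-yl]-5-methyl-2-oxo-2,5-dihydrofuran-3-yl trifluoromethanesulfonate F9. Palladium-catalysed formate reduction of the enol triflate (Pd(OAc)2, PPh3, HCO2H, Et3N, DMF) should then give 30.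

Further compounds
F1 | step 15 | (4R,6R,8E)-4-[(tert-butyldimethylsilyl)peroxy]-9-iodo-4,6,8-trimethylnon-8-en-2-one | I/C=C(\C)C[C@@H](C)C[C@](OO[Si](C)(C)C(C)(C)C)(C)CC(C)=O
F2 | step 15 | (3S,5R,7R,9E)-5-[(tert-butyldimethylsilyl)peroxy]-10-iodo-3,5,7,9-tetramethyldeca-1,9-dien-3-ol | I/C=C(\C)C[C@@H](C)C[C@](OO[Si](C)(C)C(C)(C)C)(C)C[C@](C)(O)C=C
F3 | step 15 | (3R,5R,7R,9E)-5-[(tert-butyldimethylsilyl)peroxy]-10-iodo-3,5,7,9-tetramethyldeca-1,9-dien-3-ol | I/C=C(\C)C[C@@H](C)C[C@](OO[Si](C)(C)C(C)(C)C)(C)C[C@@](C)(O)C=C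
F4 | step 15 | (3S,5R,7R,9E)-5-[(tert-butyldimethylsilyl)peroxy]-10-iodo-3,5,7,9-tetramethyldeca-1,9-dien-3-yl acrylate | I/C=C(\C)C[C@@H](C)C[C@](OO[Si](C)(C)C(C)(C)C)(C)C[C@](C)(OC(=O)C=C)C=C
F5 | step 12 | (2S,4S,6R,8E)-4-hydroxy-9-iodo-4,6,8-trimethylnon-8-en-2-yl 4-nitrobenzoate | I/C=C(\C)C[C@@H](C)C[C@@](O)(C)C[C@H](C)OC(=O)c1ccc(cc1)[N+](=O)[O-]
F6 | step 12 | (2S,4R,6R,8E)-4-hydroperoxy-9-iodo-4,6,8-trimethylnon-8-en-2-yl 4-nitrobenzoate | I/C=C(\C)C[C@@H](C)C[C@](OO)(C)C[C@H](C)OC(=O)c1ccc(cc1)[N+](=O)[O-]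
F7 | step 12 | (2S,4S,6R,8E)-4-hydroperoxy-9-iodo-4,6,8-trimethylnon-8-en-2-yl 4-nitrobenzoate | I/C=C(\C)C[C@@H](C)C[C@@](OO)(C)C[C@H](C)OC(=O)c1ccc(cc1)[N+](=O)[O-]
F8 | step 17 | (5S)-5-[(2R,4R,6E)-2-[(tert-butyldimethylsilyl)peroxy]-7-iodo-2,4,6-trimethylhept-6-en-1-yl]-5-methyl-2-oxo-2,5-dihydrofuran-3-yl trifluoromethanesulfonate | I/C=C(\C)C[C@@H](C)C[C@](OO[Si](C)(C)C(C)(C)C)(C)C[C@]1(C)OC(=O)C(OS(=O)(=O)C(F)(F)F)=C1
F9 | step 17 | (5S)-5-[(2R,4R,6E,8E)-2-[(tert-butyldimethylsilyl)peroxy]-2,4,6,8-tetramethyl-10-phenyldeca-6,8-dien-1-yl]-5-methyl-2-oxo-2,5-dihydrofuran-3-yl trifluoromethanesulfonate | CC(=C\Cc1ccccc1)/C=C(\C)C[C@@H](C)C[C@](OO[Si](C)(C)C(C)(C)C)(C)C[C@]1(C)OC(=O)C(OS(=O)(=O)C(F)(F)F)=C1
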